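The numbers in the tables stem from a simulated flask on assumed constants, and the scatter is random.

Percentage points of excess are the wrong unit for your hunch that a single-handed catalyst gives one excess whatever its charge. At their last readings the red run stands at 12.4% and the ochre run at 16.0%, with a reading scattering by 1 percentage point.

| setting | red | ochre | winter | noon |
|---|---|---|---|---|
| left-handed substrate | 0.10 M | 0.10 M | 0.10 M | 0.10 M |
| right-handed substrate | 0.10 M | 0.10 M | 0.10 M | 0.10 M |
| reagent | 0.10 M | 0.10 M | 0.100 M | 0.100 M |
| free catalyst | 0.31 mM | 0.73 mM | 0.61 mM | 0.15 mM |
| remark | run made earlier | run made earlier |  |  |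
| time |  |  | 15 min | 15 min |

- red (time / min: right-handed substrate / %, left-handed substrate / %): 2.00: 47.1, 44.9; 4.00: 45.3, 39.7; 6.00: 45.4, 37.5; 8.00: 46.6, 35.9; 10.0: 45.4, 35.4
- ochre (time / min: right-handed substrate / %, left-handed substrate / %): 1.00: 49.2, 43.1; 2.50: 47.6, 37.7; 5.00: 42.6, 33.8; 8.00: 42.3, 28.7; 10.0: 41.4, 30.0

(scatter of a reading: 1 percentage point)

- free catalyst is single-handed; left-handed substrate and right-handed substrate are mirror images of each other, charged as a racemate, each of them at the stated concentration
- what was read earlier has a scatter of 1 percentage point, one standard deviation
- an excess is the difference of the two amounts in percent of their sum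
- an excess is below zero if the other one leads

- the winner by excess of right-handed substrate over left-handed substrate among what is left of the two; "neither" if no more than 2 percentage points parts them (winter / noon / neither)
- excess of right-handed substrate over left-handed substrate among what is left of the two at the end, winter
- excess of right-handed substrate over left-handed substrate among what is left of the two at the end, noon

What should hold steady is another number. Pooling the last readings of red and ochre, I read 3.00 for the sorting ratio (selectivity factor), the log loss of left-handed substrate, meaning the natural log of charged over remaining, divided by the same log loss of right-handed substrate. Given that ratio, you need just the left-handed log loss to get an excess.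

Red lost 0.345 at 0.31 mM of catalyst, ochre 0.511 at 0.73 mM. So 2.35 times the catalyst gave 1.48 times the loss, a power of 0.457. Those are losses at 10.0 min, not end values: red's left-handed substrate reads 35.9% and then 35.4%, a step inside the scatter of 1 point, so it shows no stall. I carry the power across all the same, so what follows are figures for 10.0 min, likely low for the 15 min asked. Winter loses 0.471, which gives 15.6%. Noon, below any charge yet run, loses 0.248, which gives 8.24%. Winter leads.

The forecast says winter, with 16% for winter and 6.5% for noon, lower than my noon figure, on the ground that “This points to the catalyst dying”.

The flask gives winter, with 19.8% for winter and 8.89% for noon, both above my figures.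

    reagent + free catalyst + left-handed substrate → free catalyst + left-handed product (k = 37.6 M⁻² s⁻¹)
    reagent + free catalyst + right-handed substrate → free catalyst + right-handed product (k = 12.6 M⁻² s⁻¹)
    reagent ⇌ dormant form (K = 1.20, k = 9.24 × 10⁻⁴ s⁻¹)
    2 free catalyst → spent catalyst (k = 0.876 M⁻¹ s⁻¹)

Winter's left-handed substrate is still falling, 31.2% at 7.50 min and 27.4% at 15.0 min. Put the 55% of it remaining through the ratio of 3.00 and you get 19.7%. A further flask, like noon but charged with 6.0 × 10⁻⁵ M of free catalyst, keeps 88% of its left-handed substrate, the ratio turns that into 4.26%, and that flask stands at 4.28%.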